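**Plan**

- Names used: ring A arene, B oxepane, C cyclopentane, D cyclohexane, E cyclopropane. C1 is the benzylic CH(isobutyl), C2 C(CH3), C3 the CH shared by B/C/D, C4 C–O, C5/C6 the CH2 groups of ring C, C7 CH(CH3), C8 CH2, C9/C10 the cyclopropane CH (C10 on C3), C11 C(CH3)2.
- Retrosynthesis: cut both Ar–CHO bonds, then O–C4 together with C7–H (leaving a C4=C7 alkene), then C8–C9 and C10–C3 in one stroke. The diene C3=C4–C7=C8 then goes back to an enyne, and C2–C6 and C2–CH3 to lactone enolate alkylations.
- Enabling feature: ring D is a cyclohexane cis-fused to the gem-dimethylcyclopropane E at C9–C10, and its vicinal pair C4(OAr)/C7(H) lies directly across the ring from that bond. Taking ArO–H out turns ring D into a 3-carene-type cyclohexene, the retron of a Diels–Alder union of a 1-isopropenylcyclopentene (ring C) with 3,3-dimethylcyclopropene.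
- Forward order: ring A (phloroglucinol), temporary lactone ring (Pechmann), ring C (ring-closing enyne metathesis), rings D and E (cycloaddition), ring B (phenol onto C4), two formyl groups.
- Stereochemistry: C1 comes from a chiral copper hydride catalyst, and C2 from alkylation anti to the isobutyl group in the temporary lactone. C3, C9 and C10 come from the C2-controlled face and the exo mode of the cycloaddition, and C7 and C4 from anti addition of H+ and the tethered phenol.

Key step: step 12

Assumption: the sense of induction in step 3 is taken by analogy with related 4-substituted coumarins; if (S)-DTBM-SEGPHOS should favour the 4S lactone, the equally available (R)-ligand is used and nothing else changes.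

**Route**

Step 1
Reactants: 1 phloroglucinol; 2 ethyl 5-methyl-3-oxohexanoate
Product: 3 5,7-dihydroxy-4-(2-methylpropyl)-2H-chromen-2-one
Conditions: CF3SO3H, 0 °C to rt
Reagents that add atoms: none
Why: Pechmann condensation (transesterification, ring hydroxyalkylation, dehydration) of the threefold-symmetric, very nucleophilic phenol can give only this coumarin, which joins ring A to C1 and the isobutyl group and provides the temporary lactone ring.

Step 2
Reactants: 3 5,7-dihydroxy-4-(2-methylpropyl)-2H-chromen-2-one
Product: 4 5,7-bis(benzyloxy)-4-(2-methylpropyl)-2H-chromen-2-one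
Conditions: BnBr, K2CO3, DMF, 60 °C
Reagents that add atoms: benzyl bromide BrCc1ccccc1
Why: Williamson etherification masks both free phenols as benzyl ethers that tolerate the bases, hydrides and carbene catalysts used later and leave by hydrogenolysis.

Step 3
Reactants: 4 5,7-bis(benzyloxy)-4-(2-methylpropyl)-2H-chromen-2-one
Product: 5 (4R)-5,7-bis(benzyloxy)-4-(2-methylpropyl)chroman-2-one
Conditions: Cu(OAc)2·H2O (cat.), (S)-DTBM-SEGPHOS (cat.), (EtO)2MeSiH, t-BuOH, toluene, 0 °C to rt
Reagents that add atoms: none
Why: Asymmetric conjugate reduction by ligated CuH, a reaction type established for 4-substituted coumarins, delivers hydride to one face of lactone position 4 (C1 of the target) under control of the chiral bisphosphine, while t-BuOH protonates the copper enolate so that the lactone carbonyl is spared.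

Step 4
Reactants: 5 (4R)-5,7-bis(benzyloxy)-4-(2-methylpropyl)chroman-2-one
Product: 7 (3R,4R)-5,7-bis(benzyloxy)-3-methyl-4-(2-methylpropyl)chroman-2-one (3,4-trans), via lithium enolate 6 (not isolated)
Conditions: LiN(SiMe3)2, THF, −78 °C; then MeI, −78 to −40 °C
Reagents that add atoms: iodomethane CI
Why: Lactone enolate alkylation with the small electrophile first puts the methyl group anti to the pseudo-axial isobutyl group, but this centre is planarised again in step 6, so its configuration is of no consequence.

Step 5
Reactants: 8 pent-3-yn-1-ol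
Product: 9 pent-3-yn-1-yl trifluoromethanesulfonate
Conditions: (CF3SO2)2O, 2,6-lutidine, CH2Cl2, −78 °C, used at once
Reagents that add atoms: trifluoromethanesulfonic anhydride O=S(=O)(OS(=O)(=O)C(F)(F)F)C(F)(F)F
Why: O-Sulfonylation of the primary alcohol gives an electrophile that alkylates a hindered enolate at low temperature and so outruns the E2 elimination typical of homopropargylic halides.

Step 6
Reactants: 7 (3R,4R)-3-methyl lactone; 9 pent-3-yn-1-yl trifluoromethanesulfonate
Product: 11 (3R,4S)-5,7-bis(benzyloxy)-3-methyl-4-(2-methylpropyl)-3-(pent-3-yn-1-yl)chroman-2-one (methyl cis and pentynyl trans to isobutyl), via lithium enolate 10 (not isolated)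
Conditions: LiN(iPr)2, THF–DMPU, −78 °C; then 9, −78 to −40 °C
Reagents that add atoms: none
Why: Diastereoselective enolate alkylation creates the quaternary centre C2, because peri strain with the 5-benzyloxy group holds the isobutyl group pseudo-axial over one face of the flat enolate, so the triflate attacks the other face and ends trans to isobutyl with the methyl group cis.

Step 7
Reactants: 11 (3R,4S)-3-methyl-3-(pent-3-yn-1-yl) lactone
Product: 12 (3R,4S)-5,7-bis(benzyloxy)-3-methyl-4-(2-methylpropyl)-3-(pent-3-yn-1-yl)chroman-2-ol (lactol, both anomers)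
Conditions: iBu2AlH, CH2Cl2, −78 °C; aq. potassium sodium tartrate
Reagents that add atoms: none
Why: Partial lactone reduction with iBu2AlH stops at the lactol because the tetrahedral aluminium alkoxide next to the quaternary carbon survives at −78 °C until work-up, and the new anomeric centre is lost in step 8.

Step 8
Reactants: 12 lactol
Product: 13 3,5-bis(benzyloxy)-2-[(4R,5S)-5-ethenyl-2,5-dimethyldec-8-yn-4-yl]phenol
Conditions: Ph3PCH3Br, NaN(SiMe3)2 (excess ylide), THF, 0 to 40 °C
Reagents that add atoms: methyltriphenylphosphonium bromide C[P+](c1ccccc1)(c1ccccc1)c1ccccc1.[Br-]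
Why: Wittig methylenation of the hydroxy aldehyde in equilibrium with the lactol opens the temporary ring, frees the phenol needed for ring B and makes C3 a vinyl CH, with no epimerisation possible because the α-carbon C2 is quaternary.

Step 9
Reactants: 13 enyne phenol
Product: 14 3,5-bis(benzyloxy)-2-{(1R)-3-methyl-1-[(1S)-1-methyl-3-(prop-1-en-2-yl)cyclopent-2-en-1-yl]butyl}phenol
Conditions: second-generation Grubbs catalyst (H2IMes)(PCy3)Cl2Ru=CHPh (cat.), ethylene (1 atm), toluene, 80 °C
Reagents that add atoms: none
Why: Ring-closing enyne metathesis in the exo mode, well known for 1,6-enynes with methyl-capped alkynes, joins C3 to C4 and moves the terminal CH2 to C7 as C8, giving the 1-isopropenylcyclopentene without touching C1 or C2, while ethylene keeps the ruthenium methylidene alive.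

Step 10
Reactants: 15 1-bromo-2-methylprop-1-ene
Product: 16 1,1,2-tribromo-3,3-dimethylcyclopropane (racemic)
Conditions: CHBr3, 50% aq. NaOH, BnEt3NCl (cat.), 0 °C to rt
Reagents that add atoms: bromoform BrC(Br)Br
Why: [2+1] Cycloaddition of dibromocarbene, generated from bromoform under phase-transfer conditions, to the trisubstituted bromoalkene gives the tribromide, whose single racemic stereocentre disappears in step 11.

Step 11
Reactants: 16 1,1,2-tribromo-3,3-dimethylcyclopropane
Product: 19 3,3-dimethylcyclopropene, via 1-bromo-3,3-dimethylcyclopropene 17 (not isolated), via 1-lithio-3,3-dimethylcyclopropene 18 (not isolated)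
Conditions: MeLi (2.1 equiv), Et2O, −78 to 0 °C; then H2O; volatile product swept with N2 into CH2Cl2 at −78 °C
Reagents that add atoms: none
Why: Bromine–lithium exchange at the CBr2 carbon with 1,2-elimination of LiBr gives the bromocyclopropene, a second exchange gives the cyclopropenyllithium, and water protonates it, a sequence established for 1,1,2-trihalocyclopropanes.

Step 12
Reactants: 14 diene phenol; 19 3,3-dimethylcyclopropene
Product: 20 carene-type adduct (rings C, D and E complete; C4=C7 alkene; C10 cis to the C2 methyl group on ring C; C11 syn to C3–H on ring D; phenol free)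
Conditions: 19 (about 10 equiv), BHT (trace), CH2Cl2, 12 kbar, 40 °C
Reagents that add atoms: none
Why: Concerted, suprafacial [4π+2π] Diels–Alder cycloaddition in which the s-cis C3=C4–C7=C8 diene of 14 adds across the strained C9=C10 bond of 19, the release of about half of the cyclopropene strain and the strongly negative activation volume (hence the pressure) making up for the missing electronic activation. The closest known reactions are the additions of cyclopropene itself and of 3,3-disubstituted cyclopropenes (cyclopropenone acetals, 3,3-dihalocyclopropenes) to open-chain and semicyclic dienes, which take the exo course. Ring D is closed in this intermolecular [4+2] mode (C8–C9 and C10–C3 formed together) and ring E is carried in intact, leaving the C4=C7 alkene exactly where ring B must be closed. C3 is set by the neighbouring quaternary centre C2, the dienophile adding to the diene face that bears the C2 methyl group and not the large C1 (aryl, isobutyl) branch; C9 and C10 are cis by suprafacial addition, and their sense follows from the exo transition state (C11 turned away from C4/C7), since the endo alternative would drive a C11 methyl group into the diene, so that C11 ends syn to C3–H as in the target. No regiochemical question arises because 19 is symmetric; the diene is the only reactive π system of 14, and 19, having no hydrogen on C11, cannot consume itself by ene dimerisation and therefore tolerates long reaction times in excess.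

Step 13
Reactants: 20 carene-type adduct
Product: 21 dibenzyl ether of the pentacycle (rings A–E complete; O on C4, CH3 on C7, C3–H and C11 all on one face of ring D)
Conditions: camphor-10-sulfonic acid (20 mol %), CH2Cl2, −20 °C to rt
Reagents that add atoms: none
Why: Brønsted acid-catalysed intramolecular Markovnikov hydroalkoxylation of the tetrasubstituted C4=C7 alkene, in which, as with 3-carene, the proton reaches C7 from the face of ring D opposite C11 and the tertiary C4 cation can be captured only by the ortho-phenol that C1 and C2 hold over the other face, so this anti addition closes ring B and sets C7 (methyl syn to oxygen) and C4 together.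

Step 14
Reactants: 21 dibenzyl ether of the pentacycle
Product: 22 pentacyclic bis-phenol (both benzyl groups replaced by H)
Conditions: H2 (1 atm), 10% Pd/C, EtOAc–EtOH, rt
Reagents that add atoms: none
Why: Hydrogenolysis cleaves the two benzyl aryl ethers, while the tertiary alkyl aryl ether (not benzylic on its alkyl side) and the unconjugated alkyl-substituted cyclopropane are inert under these mild conditions.

Step 15
Reactants: 22 pentacyclic bis-phenol
Product: 24 target CNP0202714.1, via bis(iminium) salt 23 (not isolated)
Conditions: POCl3, DMF, MeCN, 0 °C to rt; then H2O, rt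
Reagents that add atoms: N,N-dimethylformamide CN(C)C=O; water O
Why: Vilsmeier–Haack formylation attacks the two remaining aromatic C–H positions, each ortho or para to three oxygen donors and the only nucleophilic carbons present, and hydrolysis of the bis(iminium) salt liberates both aldehydes without touching a stereocentre.

**Compound list**

1 | phloroglucinol | Oc1cc(O)cc(O)c1 | starting material
2 | ethyl 5-methyl-3-oxohexanoate | CCOC(=O)CC(=O)CC(C)C | starting material
3 | 5,7-dihydroxy-4-(2-methylpropyl)-2H-chromen-2-one | CC(C)CC1=CC(=O)Oc2cc(O)cc(O)c12 | intermediate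
4 | 5,7-bis(benzyloxy)-4-(2-methylpropyl)-2H-chromen-2-one | CC(C)CC1=CC(=O)Oc2cc(OCc3ccccc3)cc(OCc3ccccc3)c12 | intermediate
5 | (4R)-5,7-bis(benzyloxy)-4-(2-methylpropyl)chroman-2-one | CC(C)C[C@H]1c2c(OCc3ccccc3)cc(OCc3ccccc3)cc2OC(=O)C1 | intermediate
6 | lithium enolate of 5 | CC(C)C[C@H]1c2c(OCc3ccccc3)cc(OCc3ccccc3)cc2OC([O-])=C1.[Li+] | intermediate
7 | (3R,4R)-5,7-bis(benzyloxy)-3-methyl-4-(2-methylpropyl)chroman-2-one | CC(C)C[C@H]1c2c(OCc3ccccc3)cc(OCc3ccccc3)cc2OC(=O)[C@@H]1C | intermediate
8 | pent-3-yn-1-ol | CC#CCCO | starting material
9 | pent-3-yn-1-yl trifluoromethanesulfonate | CC#CCCOS(=O)(=O)C(F)(F)F | intermediate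
10 | lithium enolate of 7 | CC(C)C[C@H]1c2c(OCc3ccccc3)cc(OCc3ccccc3)cc2OC([O-])=C1C.[Li+] | intermediate
11 | (3R,4S)-5,7-bis(benzyloxy)-3-methyl-4-(2-methylpropyl)-3-(pent-3-yn-1-yl)chroman-2-one | CC(C)C[C@H]1c2c(OCc3ccccc3)cc(OCc3ccccc3)cc2OC(=O)[C@]1(C)CCC#CC | intermediate
12 | (3R,4S)-lactol of 11, both anomers | CC(C)C[C@H]1c2c(OCc3ccccc3)cc(OCc3ccccc3)cc2OC(O)[C@]1(C)CCC#CC | intermediate
13 | 3,5-bis(benzyloxy)-2-[(4R,5S)-5-ethenyl-2,5-dimethyldec-8-yn-4-yl]phenol | CC(C)C[C@@H](c1c(O)cc(OCc2ccccc2)cc1OCc1ccccc1)[C@](C)(C=C)CCC#CC | intermediate
14 | 3,5-bis(benzyloxy)-2-{(1R)-3-methyl-1-[(1S)-1-methyl-3-(prop-1-en-2-yl)cyclopent-2-en-1-yl]butyl}phenol | CC(C)C[C@@H](c1c(O)cc(OCc2ccccc2)cc1OCc1ccccc1)[C@@]1(C)CCC(C(C)=C)=C1 | intermediate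
15 | 1-bromo-2-methylprop-1-ene | CC(C)=CBr | starting material
16 | 1,1,2-tribromo-3,3-dimethylcyclopropane (racemic) | CC1(C)C(Br)C1(Br)Br | intermediate
17 | 1-bromo-3,3-dimethylcyclopropene | CC1(C)C=C1Br | intermediate
18 | 1-lithio-3,3-dimethylcyclopropene | CC1(C)C=C1[Li] | intermediate
19 | 3,3-dimethylcyclopropene | CC1(C)C=C1 | intermediate
20 | carene-type Diels–Alder adduct (C4=C7 alkene, free phenol) | CC(C)C[C@@H](c1c(O)cc(OCc2ccccc2)cc1OCc1ccccc1)[C@@]1(C)CCC2=C(C)C[C@@H]3[C@H]([C@H]12)C3(C)C | intermediate
21 | dibenzyl ether of the pentacycle | CC(C)C[C@H]1c2c(OCc3ccccc3)cc(OCc3ccccc3)cc2O[C@]23CC[C@@]1(C)[C@H]2[C@H]1[C@@H](C[C@@H]3C)C1(C)C | intermediate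
22 | pentacyclic bis-phenol | CC(C)C[C@H]1c2c(O)cc(O)cc2O[C@]23CC[C@@]1(C)[C@H]2[C@H]1[C@@H](C[C@@H]3C)C1(C)C | intermediate
23 | bis(dimethyliminium) salt of 24, drawn as bis(dichlorophosphate) | CC(C)C[C@H]1c2c(O)c(C=[N+](C)C)c(O)c(C=[N+](C)C)c2O[C@]23CC[C@@]1(C)[C@H]2[C@H]1[C@@H](C[C@@H]3C)C1(C)C.[O-]P(Cl)(Cl)=O.[O-]P(Cl)(Cl)=O | intermediate
24 | CNP0202714.1 | CC(C)C[C@H]1c2c(O)c(C=O)c(O)c(C=O)c2O[C@]23CC[C@@]1(C)[C@H]2[C@H]1[C@@H](C[C@@H]3C)C1(C)C | target

Total steps: 15. Longest linear sequence: 12 steps (1–4, 6–9, 12–15).

**Steps most likely to fail**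

**Step 12.** The cycloaddition may be too slow, because the dienophile carries a gem-dimethyl group beside the reacting bond and the C3 terminus of the diene is neopentyl. Ene-type addition of 19 to allylic C–H bonds, or oligomerisation under pressure, could then overtake it.

The fallback sets out from 18 (made as in step 11) and 14.
- Quenching 18 with benzenesulfonyl fluoride instead of water would give 3,3-dimethyl-1-(phenylsulfonyl)cyclopropene F1. This is a LUMO-lowered and still strained dienophile of the electron-poor gem-dimethylcyclopropene class that adds to open-chain dienes.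
- Heating F1 with 14 in toluene would give, through the same exo approach anti to the C1 branch, the C9-phenylsulfonyl adduct F2. The orientation of the unsymmetrical dienophile is of no consequence, since the sulfonyl group is removed.
- Reductive desulfonylation with sodium amalgam and Na2HPO4 in MeOH replaces sulfur by hydrogen, with the cis ring fusion enforced by the bicycle, and comes back to the route at 20.

**Step 13.** After protonation, a 1,2-hydride shift from C3 to C4 may outrun ring closure and pass the charge to the cyclopropylcarbinyl position. That would open ring E or close the ether at the wrong carbon. Reversible protonation may also erode the C7 configuration.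

The fallback sets out from 20 and avoids a free cation.
- N-(Phenylselanyl)phthalimide with catalytic camphor-10-sulfonic acid in CH2Cl2 at low temperature would form the seleniranium ion on the face opposite C11.
- The tethered phenol would open it anti at C4 to give the C7 phenylselenide F3.
- Bu3SnH and AIBN in toluene at 80 °C would then replace selenium by hydrogen. The tertiary C7 radical takes hydrogen from the face opposite C11 and the aryloxy group, which comes back to the route at 21.

**Step 9.** Initiation at the neopentyl vinyl group may be sluggish. Closure may also stray into the endo mode, or the reaction may stop after cross metathesis of the alkyne with ethylene.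

The fallback sets out from 7 and builds ring C by carbonyl chemistry.
- Enolate 10 would be alkylated with 2-(3-iodopropyl)-2-methyl-1,3-dioxolane (same anti approach) to give ketal lactone F4.
- iBu2AlH would reduce F4 to ketal lactol F5.
- Aqueous HCl in THF would free keto lactol F6.
- KOH in MeOH would close the five-membered ring by intramolecular aldol condensation of the ketone α-CH2 (C4) onto the non-enolisable aldehyde (C3), giving acetylcyclopentene F7.
- Wittig methylenation of the ketone comes back to the route at 14.

**Further compounds**

F1 | step 12 | 3,3-dimethyl-1-(phenylsulfonyl)cyclopropene | CC1(C)C=C1S(=O)(=O)c1ccccc1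
F2 | step 12 | C9-phenylsulfonyl adduct | CC(C)C[C@@H](c1c(O)cc(OCc2ccccc2)cc1OCc1ccccc1)[C@@]1(C)CCC2=C(C)C[C@]3(S(=O)(=O)c4ccccc4)[C@H]([C@H]12)C3(C)C
F3 | step 13 | C7 phenylselenide | CC(C)C[C@H]1c2c(OCc3ccccc3)cc(OCc3ccccc3)cc2O[C@]23CC[C@@]1(C)[C@H]2[C@H]1[C@@H](C[C@@]3(C)[Se]c2ccccc2)C1(C)C
F4 | step 9 | ketal lactone | CC(C)C[C@H]1c2c(OCc3ccccc3)cc(OCc3ccccc3)cc2OC(=O)[C@]1(C)CCCC1(C)OCCO1
F5 | step 9 | ketal lactol | CC(C)C[C@H]1c2c(OCc3ccccc3)cc(OCc3ccccc3)cc2OC(O)[C@]1(C)CCCC1(C)OCCO1
F6 | step 9 | keto lactol | CC(C)C[C@H]1c2c(OCc3ccccc3)cc(OCc3ccccc3)cc2OC(O)[C@]1(C)CCCC(C)=O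
F7 | step 9 | acetylcyclopentene | CC(C)C[C@@H](c1c(O)cc(OCc2ccccc2)cc1OCc1ccccc1)[C@@]1(C)CCC(C(C)=O)=C1
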